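Count the working time.

| flask | J | G | time |
|---|---|---|---|
| epsilon | 0.800 M | 0.640 M |  |
| delta | 0.400 M | 0.240 M |  |
| alpha | 0.800 M | 1.30 M |  |
| beta | 0.800 M | 4.20 M | 150 min |

| run | time / min | [Q] / M |
|---|---|---|
| epsilon run | 6.0 | 0.0120 |
| epsilon run | 11 | 0.0316 |
| epsilon run | 22 | 0.0721 |
| epsilon run | 41 | 0.1346 |
| epsilon run | 79 | 0.1942 |
| epsilon run | 150 | 0.2203 |
| delta run | 6.0 | 0 |
| delta run | 11 | 0.0066 |
| delta run | 22 | 0.0187 |
| delta run | 41 | 0.0393 |
| delta run | 79 | 0.0673 |
| delta run | 150 | 0.0769 |
| alpha run | 6.0 | 0.0173 |
| alpha run | 11 | 0.0436 |
| alpha run | 22 | 0.1004 |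
| alpha run | 41 | 0.1696 |
| alpha run | 79 | 0.2348 |
| alpha run | 150 | 0.2784 |

(scatter of a reading: 0.002 M)

1. apparent order in [J] of the starting rate, round the charge of the epsilon run (the rate where two percent of its J have turned into Q) (one fixed amount of Q, the same in the runs compared)
2. apparent order in [G] of the starting rate, round the charge of the epsilon run (the rate where two percent of its J have turned into Q)
3. Q in the beta run at 150 min, as a share of the J charged

- Overall: J + G -> Q.
- Constant volume, constant temperature.
- An order is taken over about fifteen percent of the charge, up and down.

At the bench I expect a flask to run until its limiting reagent is used up. In the epsilon run that reagent is G, charged at less than J, so the rule promised Q at 80.0% of the J charged. The rule stopped working well before that: at 150 min the epsilon run stood at 27.5%. Its rate between 41 min and 79 min was 4.27 times its rate between 79 min and 150 min. Over the same stretch, the G that the overall equation leaves fell by a factor of 1.20, a smaller change.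

So I counted differently. I divided the Q at 150 min by the rate between 11 min and 22 min, which gives the minutes of early rate that this Q stands for. I called this the working time, and in the epsilon run I read 59.8 min. The alpha run, with more G, read shorter, at 53.9 min. With the same J charged, its Q at 150 min was still 1.26 times that of the epsilon run, its early rate being 1.40 times as high and its working time 0.901 times as long. The beta run holds 3.23 times the G of the alpha run, and as my own guess I multiplied the alpha share once more by that factor of 1.26 between the Q of the two runs, which gave me 44.0% of the J of the beta run at 150 min.

The forecast gave orders of 1 in J and 0.5 in G and a beta share of 39%, lower than mine. Of the J order it said: “No pair isolates J, so that order is inferred”.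

The flask gave 0.71 in J, below the forecast, 0.47 in G, and 36.9% of the J in the beta run at 150 min.

    J ⇌ E + L (0.009960 min⁻¹, 0.005388 M⁻¹ min⁻¹)
    E + G → Q (0.1644 M⁻¹ min⁻¹)
    G → Vy (0.01584 min⁻¹)
    J → Qa (0.01614 min⁻¹)

Where two percent of the J of the epsilon run had turned, the rate of the alpha run was 0.0047 M min⁻¹, which is 1.4 times that of the epsilon run at the same amount of Q. The beta share divided by the working time of the alpha run comes to 0.00685 min⁻¹ as a fraction of the J charged. The working time of the epsilon run, multiplied by that run's own rate of 0.0035 M min⁻¹, gives 26.0% of its J, and its reading at 150 min was 27.5%.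

The data were generated by integration from invented constants, noise included.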